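**Retrosynthetic overview**
- **Enabling feature.** Number the carbocycle C1 = CH(aryl), C2=C3(CH3), C4H2, C5H2, C6 = quaternary C bearing CH3 and the styryl arm. C1 is allylic to C2=C3, so exchanging C3–CH3 for C3–O makes C1–C2=C3–O the enolate left by a 1,4-addition. C1 is therefore the β-carbon of a 4,4-disubstituted cyclohex-2-enone.
- **Last disconnections.** C3–CH3 comes from Negishi methylation of an alkenyl nonaflate. The key event forms C1–C6' (C6' = C6 of a 7-methoxycoumarin) by rhodium/BINAP-catalysed 1,4-addition of a coumarin-6-ylzinc reagent to the styrylcoumarin enone, with Me3SiCl capture of the enolate.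
- **Enone half.** Heck reaction of 6-iodo-7-methoxycoumarin with (R)-4-ethenyl-4-methylcyclohex-2-enone. The same iodide also supplies the zinc reagent, so both coumarin units come from one building block.
- **Quaternary centre and carbocycle.** Enantioselective Diels–Alder reaction of 1-dimethylamino-3-silyloxybutadiene with methacrolein, then Wittig methylenation and HF unmasking.
- **Ring order.** Coumarin pyranone ring first (Wittig–lactonisation of an iodosalicylaldehyde), then the carbocycle (Diels–Alder). No ring is formed afterwards.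

Key step: step 8

Assumption: the (R,R)-enantiomer of the TADDOL catalyst is taken to deliver the (1S)-cycloadduct of step 3. If the sense of induction is opposite, the equally available (S,S)-enantiomer is used and nothing else changes.

Step 1
Reactants: 1 2-hydroxy-4-methoxybenzaldehyde
Product: 2 2-hydroxy-5-iodo-4-methoxybenzaldehyde
Conditions: NIS (1.05 equiv), CF3CO2H (cat.), MeCN, 0 °C to rt
Reagents that add atoms: N-iodosuccinimide, O=C1CCC(=O)N1I
Why: Electrophilic aromatic iodination should occur at C5, which is para to OH and ortho to OCH3 and is the only doubly activated position not wedged between two oxygen substituents.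

Step 2
Reactants: 2 2-hydroxy-5-iodo-4-methoxybenzaldehyde
Product: 4 6-iodo-7-methoxy-2H-chromen-2-one, via hydroxycinnamate ester 3 (not isolated)
Conditions: Ph3P=CHCO2Et (1.2 equiv), PhNEt2, reflux (ca. 215 °C)
Reagents that add atoms: ethyl (triphenylphosphoranylidene)acetate, CCOC(=O)C=P(c1ccccc1)(c1ccccc1)c1ccccc1
Why: Wittig olefination of a salicylaldehyde, followed at reflux by thermal E/Z equilibration and lactonisation with loss of ethanol, is the standard one-flask coumarin synthesis, and the aryl iodide is a spectator.

Step 3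
Reactants: 5 (E)-3-(tert-butyldimethylsilyloxy)-N,N-dimethylbuta-1,3-dien-1-amine; 6 methacrolein
Product: 7 (1S,2R)-4-(tert-butyldimethylsilyloxy)-2-(dimethylamino)-1-methylcyclohex-3-ene-1-carbaldehyde
Conditions: (R,R)-1-naphthyl-TADDOL (20 mol %), toluene, −80 °C; volatiles removed cold, crude 7 used at once
Reagents that add atoms: none
Why: In this hydrogen-bond-catalysed enantioselective Diels–Alder reaction of an aminosiloxydiene with an α-substituted acrolein, the amino terminus of 5 bonds to the α-carbon of 6 and the TADDOL-bound formyl group reacts endo with one face shielded by a naphthyl ring, which sets the quaternary centre (1S) and, transiently, C2 (NMe2 cis to CHO).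

Step 4
Reactants: 7 (1S,2R)-4-(tert-butyldimethylsilyloxy)-2-(dimethylamino)-1-methylcyclohex-3-ene-1-carbaldehyde
Product: 8 (1R,6R)-3-(tert-butyldimethylsilyloxy)-6-ethenyl-N,N,6-trimethylcyclohex-2-en-1-amine
Conditions: Ph3PCH3Br, KOt-Bu, THF, 0 °C; then 7, −78 °C to rt
Reagents that add atoms: methyltriphenylphosphonium bromide (as its ylide), C[P+](c1ccccc1)(c1ccccc1)c1ccccc1.[Br-]
Why: Wittig methylenation of a non-enolisable neopentyl aldehyde leaves the silyl enol ether and tertiary amine untouched, and the quaternary centre cannot epimerise (the descriptor changes only through CIP priorities).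

Step 5
Reactants: 8 (1R,6R)-3-(tert-butyldimethylsilyloxy)-6-ethenyl-N,N,6-trimethylcyclohex-2-en-1-amine
Product: 10 (R)-4-ethenyl-4-methylcyclohex-2-en-1-one, via aminoketone 9 (not isolated)
Conditions: HF (48 % aq.)/MeCN 1:9, 0 °C to rt; NaHCO3 work-up
Reagents that add atoms: none
Why: Cleavage of the silyl enol ether gives a β-aminoketone that loses dimethylamine by E1cB elimination, the standard unmasking of aminosiloxydiene cycloadducts, which erases the auxiliary amino stereocentre and leaves the quaternary centre untouched.

Step 6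
Reactants: 10 (R)-4-ethenyl-4-methylcyclohex-2-en-1-one; 4 6-iodo-7-methoxy-2H-chromen-2-one
Product: 11 7-methoxy-6-{(E)-2-[(1R)-1-methyl-4-oxocyclohex-2-en-1-yl]ethenyl}-2H-chromen-2-one
Conditions: Pd(OAc)2 (5 mol %), n-Bu4NCl, NaHCO3, DMF, 65 °C
Reagents that add atoms: none
Why: In this Mizoroki–Heck reaction the monosubstituted vinyl group inserts much faster than the cyclic enone alkene, the aryl group goes to the terminal carbon, and because the allylic carbon is quaternary, β-hydride elimination can only give the (E)-styrene.

Step 7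
Reactants: 4 6-iodo-7-methoxy-2H-chromen-2-one
Product: 12 (7-methoxy-2-oxo-2H-chromen-6-yl)zinc iodide (THF solution, LiCl present)
Conditions: Zn dust (activated with cat. BrCH2CH2Br and Me3SiCl), LiCl, THF, 25 to 50 °C; solution titrated and used directly
Reagents that add atoms: zinc, [Zn]
Why: LiCl-promoted direct insertion of zinc into an aryl iodide is assisted here by the ortho-methoxy group, and arylzinc halides tolerate the lactone and its conjugated alkene.

Step 8
Reactants: 11 7-methoxy-6-{(E)-2-[(1R)-1-methyl-4-oxocyclohex-2-en-1-yl]ethenyl}-2H-chromen-2-one; 12 (7-methoxy-2-oxo-2H-chromen-6-yl)zinc iodide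
Product: 13 7-methoxy-6-{(1S,6R)-6-[(E)-2-(7-methoxy-2-oxo-2H-chromen-6-yl)ethenyl]-6-methyl-3-(trimethylsilyloxy)cyclohex-2-en-1-yl}-2H-chromen-2-one
Conditions: [RhCl(C2H4)2]2 (2.5 mol %), (R)-BINAP (5.5 mol %), 12 (2 equiv), Me3SiCl (2.5 equiv), THF, 20 to 40 °C; cold aq. NaHCO3 work-up, no chromatography
Reagents that add atoms: chlorotrimethylsilane, C[Si](C)(C)Cl
Why: Transmetalation from zinc gives an (R)-BINAP-bound monovalent aryl-rhodium species that inserts the enone alkene of 11 and delivers the aryl group to the β-carbon next to the quaternary centre; the oxa-π-allyl-rhodium enolate is then O-silylated by Me3SiCl, which returns the Rh–Cl catalyst and fixes the new C=C exactly where the trisubstituted alkene of the target lies. The closest known reaction type is the rhodium/BINAP-catalysed asymmetric 1,4-addition of arylzinc halides to cyclic enone-type acceptors in the presence of chlorotrimethylsilane (Hayashi–Miyaura family), which releases silyl enol ethers under aprotic conditions. No ring is closed; the step joins the C19 and C10 halves at the most hindered C–C bond of the target. The new stereocentre (S) is set by the ligand, since (R)-BINAP is the enantiomer that turns cyclohex-2-enone into (R)-3-arylcyclohexanones, which on 11 means attack on the ring face that carries CH3 and is anti to the styryl arm; the substrate should reinforce this because the longer styryl arm screens the opposite face (matched pair), and residual (S)-11 is diverted to a separable cis diastereomer. The step needs chemoselectivity for the ketone-conjugated alkene over the two coumarin C3=C4 bonds and the styryl alkene, and this is secured because coumarins are much poorer acceptors for aryl-rhodium species than cyclic enones at ambient temperature, arylzinc halides do not add to ketones or lactones without catalyst, and the styryl alkene is unactivated. The regiochemistry of the enol ether needs no selection, because the enolate is trapped where it is born.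

Step 9
Reactants: 13 silyl enol ether of step 8
Product: 14 (3S,4R)-3-(7-methoxy-2-oxo-2H-chromen-6-yl)-4-[(E)-2-(7-methoxy-2-oxo-2H-chromen-6-yl)ethenyl]-4-methylcyclohex-1-en-1-yl nonafluorobutane-1-sulfonate
Conditions: n-C4F9SO2F (1.5 equiv), n-Bu4N[Ph3SiF2] (10 mol %), THF, 0 °C to rt
Reagents that add atoms: nonafluorobutane-1-sulfonyl fluoride, O=S(=O)(F)C(F)(F)C(F)(F)C(F)(F)C(F)(F)F
Why: In this fluoride-catalysed exchange of a silyl enol ether for an alkenyl nonaflate, catalytic fluoride releases the ammonium enolate, which is O-sulfonylated faster than it can equilibrate and regenerates fluoride, so the alkene position and both stereocentres are retained.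

Step 10
Reactants: 14 alkenyl nonaflate of step 9
Product: 15 7-methoxy-6-{(1S,6R)-6-[(E)-2-(7-methoxy-2-oxo-2H-chromen-6-yl)ethenyl]-3,6-dimethylcyclohex-2-en-1-yl}-2H-chromen-2-one (target)
Conditions: MeZnCl (2 equiv), Pd(PPh3)4 (5 mol %), THF, rt to 50 °C
Reagents that add atoms: methylzinc chloride, C[Zn]Cl
Why: Negishi cross-coupling of an alkenyl sulfonate proceeds with retention of the alkene position, methyl carries no β-hydrogen, and the organozinc reagent leaves the lactones, the styrene and the allylic stereocentre untouched.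

**Compound list**
1 | 2-hydroxy-4-methoxybenzaldehyde | COc1ccc(C=O)c(O)c1 | starting material
2 | 2-hydroxy-5-iodo-4-methoxybenzaldehyde | COc1cc(O)c(C=O)cc1I | intermediate
3 | ethyl (E)-3-(2-hydroxy-5-iodo-4-methoxyphenyl)prop-2-enoate (not isolated) | CCOC(=O)/C=C/c1cc(I)c(OC)cc1O | intermediate
4 | 6-iodo-7-methoxy-2H-chromen-2-one | COc1cc2oc(=O)ccc2cc1I | intermediate
5 | (E)-3-(tert-butyldimethylsilyloxy)-N,N-dimethylbuta-1,3-dien-1-amine | CN(C)/C=C/C(=C)O[Si](C)(C)C(C)(C)C | starting material
6 | methacrolein | CC(=C)C=O | starting material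
7 | (1S,2R)-4-(tert-butyldimethylsilyloxy)-2-(dimethylamino)-1-methylcyclohex-3-ene-1-carbaldehyde | O=C[C@@]1(C)CCC(O[Si](C)(C)C(C)(C)C)=C[C@H]1N(C)C | intermediate
8 | (1R,6R)-3-(tert-butyldimethylsilyloxy)-6-ethenyl-N,N,6-trimethylcyclohex-2-en-1-amine | C=C[C@@]1(C)CCC(O[Si](C)(C)C(C)(C)C)=C[C@H]1N(C)C | intermediate
9 | (3R,4R)-3-(dimethylamino)-4-ethenyl-4-methylcyclohexan-1-one (not isolated) | C=C[C@@]1(C)CCC(=O)C[C@H]1N(C)C | intermediate
10 | (R)-4-ethenyl-4-methylcyclohex-2-en-1-one | C=C[C@@]1(C)CCC(=O)C=C1 | intermediate
11 | 7-methoxy-6-{(E)-2-[(1R)-1-methyl-4-oxocyclohex-2-en-1-yl]ethenyl}-2H-chromen-2-one | COc1cc2oc(=O)ccc2cc1/C=C/[C@@]1(C)CCC(=O)C=C1 | intermediate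
12 | (7-methoxy-2-oxo-2H-chromen-6-yl)zinc iodide | COc1cc2oc(=O)ccc2cc1[Zn]I | intermediate
13 | 7-methoxy-6-{(1S,6R)-6-[(E)-2-(7-methoxy-2-oxo-2H-chromen-6-yl)ethenyl]-6-methyl-3-(trimethylsilyloxy)cyclohex-2-en-1-yl}-2H-chromen-2-one | COc1cc2oc(=O)ccc2cc1/C=C/[C@@]1(C)CCC(O[Si](C)(C)C)=C[C@@H]1c1cc2ccc(=O)oc2cc1OC | intermediate
14 | (3S,4R)-3-(7-methoxy-2-oxo-2H-chromen-6-yl)-4-[(E)-2-(7-methoxy-2-oxo-2H-chromen-6-yl)ethenyl]-4-methylcyclohex-1-en-1-yl nonafluorobutane-1-sulfonate | COc1cc2oc(=O)ccc2cc1/C=C/[C@@]1(C)CCC(OS(=O)(=O)C(F)(F)C(F)(F)C(F)(F)C(F)(F)F)=C[C@@H]1c1cc2ccc(=O)oc2cc1OC | intermediate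
15 | 7-methoxy-6-{(1S,6R)-6-[(E)-2-(7-methoxy-2-oxo-2H-chromen-6-yl)ethenyl]-3,6-dimethylcyclohex-2-en-1-yl}-2H-chromen-2-one | COc1cc2oc(=O)ccc2cc1/C=C/[C@@]1(C)CCC(C)=C[C@@H]1c1cc2ccc(=O)oc2cc1OC | target

Total step count: 10. Longest linear sequence: 7 steps (3, 4, 5, 6, 8, 9, 10).

**Steps most likely to fail**

1. **Step 8.**
   - Risk: carborhodation at a β-carbon flanked by the quaternary centre, with an ortho-substituted aryl donor, may be slow. Protodemetalation, aryl homocoupling, addition to a coumarin alkene or erosion of facial selectivity could then take over.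
   - Fallback (changed order of fragment union): it sets out from 10 and 12 and comes back at 15. The same rhodium/(R)-BINAP/Me3SiCl addition is run on the small, coumarin-free vinyl enone 10, where excess reagent and higher temperature can be afforded. This gives 6-[(1S,6R)-6-ethenyl-6-methyl-3-(trimethylsilyloxy)cyclohex-2-en-1-yl]-7-methoxy-2H-chromen-2-one F1. Fluoride-catalysed exchange with n-C4F9SO2F gives the corresponding alkenyl nonaflate F2. Negishi methylation gives 6-[(1S,6R)-6-ethenyl-3,6-dimethylcyclohex-2-en-1-yl]-7-methoxy-2H-chromen-2-one F3. The styryl arm is attached last by the Heck conditions of step 6 between F3 and 4, which gives 15.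

2. **Step 3.**
   - Risk: incomplete enantiofacial discrimination, or decomposition of the sensitive β-amino aldehyde before olefination, would lower the enantiomeric purity or the supply of 10.
   - Fallback (stereocentre erased and rewritten by desymmetrisation): it sets out from 11 of any enantiomeric purity and comes back at 11. Racemic 11 is available through the uncatalysed cycloaddition followed by steps 4 to 6. Dehydrogenation with 2-iodoxybenzoic acid (DMSO, 70 °C) gives the achiral 7-methoxy-6-[(E)-2-(1-methyl-4-oxocyclohexa-2,5-dien-1-yl)ethenyl]-2H-chromen-2-one F4, whose two ring alkenes are enantiotopic. Enantioselective conjugate reduction of one of them returns (R)-11. An ene-reductase of the old-yellow-enzyme family, screened for the (R)-sense and run with NADPH recycled by glucose/glucose dehydrogenase, is proposed; this reaction type is known for 4,4-disubstituted cyclohexa-2,5-dienones.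

3. **Step 9.**
   - Risk: premature protodesilylation of the trimethylsilyl enol ether, or equilibration of the liberated enolate, would destroy the regiochemical information gained in step 8.
   - Fallback (silyl ether and sulfonate exchange bypassed): it sets out from 11 and 12 and comes back at 15. The rhodium-catalysed addition is run without chlorosilane, so that transmetalation with 12 releases the iodozinc enolate F5. After solvent exchange to toluene, F5 is O-sulfonylated directly with triflic anhydride at −78 °C to give the enol triflate F6. F6 enters the Negishi methylation of step 10 and gives 15.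

**Further compounds**
F1 | step 8 | 6-[(1S,6R)-6-ethenyl-6-methyl-3-(trimethylsilyloxy)cyclohex-2-en-1-yl]-7-methoxy-2H-chromen-2-one | C=C[C@@]1(C)CCC(O[Si](C)(C)C)=C[C@@H]1c1cc2ccc(=O)oc2cc1OC
F2 | step 8 | (3S,4R)-4-ethenyl-3-(7-methoxy-2-oxo-2H-chromen-6-yl)-4-methylcyclohex-1-en-1-yl nonafluorobutane-1-sulfonate | C=C[C@@]1(C)CCC(OS(=O)(=O)C(F)(F)C(F)(F)C(F)(F)C(F)(F)F)=C[C@@H]1c1cc2ccc(=O)oc2cc1OC
F3 | step 8 | 6-[(1S,6R)-6-ethenyl-3,6-dimethylcyclohex-2-en-1-yl]-7-methoxy-2H-chromen-2-one | C=C[C@@]1(C)CCC(C)=C[C@@H]1c1cc2ccc(=O)oc2cc1OC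
F4 | step 3 | 7-methoxy-6-[(E)-2-(1-methyl-4-oxocyclohexa-2,5-dien-1-yl)ethenyl]-2H-chromen-2-one | COc1cc2oc(=O)ccc2cc1/C=C/C1(C)C=CC(=O)C=C1
F5 | step 9 | iodozinc enolate of the 1,4-adduct of 11 and 12 | COc1cc2oc(=O)ccc2cc1/C=C/[C@@]1(C)CCC(O[Zn]I)=C[C@@H]1c1cc2ccc(=O)oc2cc1OC
F6 | step 9 | (3S,4R)-3-(7-methoxy-2-oxo-2H-chromen-6-yl)-4-[(E)-2-(7-methoxy-2-oxo-2H-chromen-6-yl)ethenyl]-4-methylcyclohex-1-en-1-yl trifluoromethanesulfonate | COc1cc2oc(=O)ccc2cc1/C=C/[C@@]1(C)CCC(OS(=O)(=O)C(F)(F)F)=C[C@@H]1c1cc2ccc(=O)oc2cc1OC
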